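**Plan**

1. Retrosynthetic cuts, in order: the C11–O aryl ether to umbelliferone; C9=C11 (one carbon added to a C9 ketone); the C2–O bond (hydroxylation of a 3-ketone enolate); C3–C4 (ring A); and finally C10–C1 and C10–CH3 (two enolate alkylations of (S)-carvone).
2. Enabling feature: C4 of ring A is a quaternary gem-dimethyl carbon lying between the carbinol carbon C3 and the ring-fusion carbon C5. This is what results when the tertiary radical derived from the carvone isopropenyl group adds to a C3 aldehyde.
3. Forward: ring B is the carvone ring. Methylation and allylation build C10, the allyl group becomes the C1–C3 aldehyde chain, and a hydrogen-atom-transfer radical cyclisation closes ring A.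
4. After that: the 3-ketone, C2 hydroxylation, reduction to the 2,3-diol (carried as its acetonide), C11 by methylenation and hydroboration, Mitsunobu coupling with umbelliferone, and deprotection.
5. Stereochemistry: C5 comes from (S)-carvone; C10 from allylation anti to the isopropenyl group; C2 and C3 from reagent approach anti to the axial C10 and C4 methyls; C9 from hydroboration anti to the C10 methyl.

Key step: step 5

Remark: drimane numbering is used for the bicyclic core; carvone C1, C2, C3, C4, C5 and C6 become C9, C8, C7, C6, C5 and C10.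
Remark: 10 is written as the equatorial C3 alcohol expected from a chair transition state; a C3 epimer, if formed, is carried on unseparated because step 6 turns C3 into a ketone.

**Step 1**
Reactants: 1 (S)-carvone
Product: 3 (5S)-2,6-dimethyl-5-(prop-1-en-2-yl)cyclohex-2-en-1-one (6-methylcarvone; both C6 epimers), via lithium dienolate 2 (not isolated)
Conditions: LiN(iPr)2, THF, −78 °C; MeI, −78 → 0 °C
Reagents that add atoms: iodomethane, CI; LiN(iPr)2, [Li+].CC(C)[N-]C(C)C (lithium, in 2 only)
Why: Kinetic deprotonation of the enone at the α′ carbon gives the cross-conjugated dienolate, which is C-methylated (enolate alkylation); the epimer mixture at the new centre is irrelevant because that carbon is enolised again in step 2.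

**Step 2**
Reactants: 3 6-methylcarvone; 4 allyl bromide
Product: 6 (5R,6R)-2,6-dimethyl-6-(prop-2-en-1-yl)-5-(prop-1-en-2-yl)cyclohex-2-en-1-one, via lithium enolate 5 (not isolated)
Conditions: LiN(iPr)2, THF, −78 °C; allyl bromide, DMPU, −78 °C → rt
Reagents that add atoms: LiN(iPr)2, [Li+].CC(C)[N-]C(C)C (lithium, in 5 only)
Why: Both epimers of 3 give the same tetrasubstituted enolate, and allyl bromide should approach anti to the neighbouring isopropenyl group (1,2-induction in enolate alkylation), which sets the quaternary carbon (future C10) with methyl cis and allyl trans to isopropenyl.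

**Step 3**
Reactants: 6 allyl ketone
Product: 8 (5R,6R)-6-(3-hydroxypropyl)-2,6-dimethyl-5-(prop-1-en-2-yl)cyclohex-2-en-1-one, via catechol boronate 7 (not isolated)
Conditions: RhCl(PPh3)3 (cat.), catecholborane, THF, 0 °C → rt; then H2O2, pH 7 phosphate buffer, EtOH, 0 °C → rt
Reagents that add atoms: catecholborane, B1Oc2ccccc2O1 (boron and catecholate, in 7 only); hydrogen peroxide, OO (hydroxyl oxygen of 8)
Why: Rhodium-catalysed anti-Markovnikov hydroboration strongly prefers the monosubstituted terminal alkene over the 1,1-disubstituted isopropenyl group and the hindered ketone, and neutral peroxide oxidises the C–B bond without nucleophilic epoxidation of the enone.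

**Step 4**
Reactants: 8 primary alcohol
Product: 9 3-[(1R,6R)-1,3-dimethyl-2-oxo-6-(prop-1-en-2-yl)cyclohex-3-en-1-yl]propanal
Conditions: Dess–Martin periodinane, CH2Cl2, 0 °C → rt
Reagents that add atoms: none
Why: Dess–Martin oxidation converts the primary alcohol into the aldehyde under neutral conditions that leave both alkenes and the enone alone.

**Step 5**
Reactants: 9 keto aldehyde
Product: 10 (4aR,6R,8aR)-6-hydroxy-2,5,5,8a-tetramethyl-4a,5,6,7,8,8a-hexahydronaphthalen-1(4H)-one
Conditions: Fe(acac)3 (50 mol %), PhSiH3, EtOH/(CH2OH)2 (5:1), degassed, 60 °C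
Reagents that add atoms: none
Why: Fe(acac)3 and PhSiH3 in ethanol generate a trivalent iron hydride that transfers a hydrogen atom to the terminal CH2 of the electron-rich isopropenyl group, creating the second C4 methyl and a tertiary radical at C4; this radical adds to the aldehyde carbon C3, and the alkoxy radical is reduced by divalent iron and protonated by the solvent, which returns trivalent iron. The closest known reaction type is the metal-hydride hydrogen-atom-transfer reductive radical cyclisation of alkene-tethered carbonyl compounds. Ring A closes in the 6-exo-trig mode through a chair-like transition state in which the C5–C4 and C10–C1 bonds are both equatorial on ring B, so the trans ring fusion already fixed by C5 and C10 is carried over unchanged. The only new stereocentre, C3, is governed by the preference of the aldehyde oxygen for the pseudo-equatorial position of that chair (hydroxyl cis to the C10 methyl), and either outcome is usable because step 6 makes C3 a ketone. The step needs hydrogen-atom transfer to the isopropenyl group and not to the enone alkene, which the electron-poor, trisubstituted character of C7=C8 secures, and it needs reduction of the alkoxy radical to outrun β-scission, which the divalent iron formed alongside the radical and the protic medium provide.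

**Step 6**
Reactants: 10 hydroxy enone
Product: 11 (4aR,8aR)-2,5,5,8a-tetramethyl-4,4a,5,7,8,8a-hexahydronaphthalene-1,6-dione
Conditions: Dess–Martin periodinane, CH2Cl2, rt
Reagents that add atoms: none
Why: Dess–Martin oxidation of the hindered secondary C3 alcohol gives the 3-ketone, and both C3 epimers converge on the same dione.

**Step 7**
Reactants: 11 ene-dione
Product: 13 (4aR,7S,8aR)-7-hydroxy-2,5,5,8a-tetramethyl-4,4a,5,7,8,8a-hexahydronaphthalene-1,6-dione, via potassium enolate 12 (not isolated)
Conditions: KN(SiMe3)2, THF, −78 °C; 2-(phenylsulfonyl)-3-phenyloxaziridine, −78 °C; AcOH quench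
Reagents that add atoms: 2-(phenylsulfonyl)-3-phenyloxaziridine, O=S(=O)(N1OC1c1ccccc1)c1ccccc1 (C2 oxygen); KN(SiMe3)2, [K+].C[Si](C)(C)[N-][Si](C)(C)C (potassium, in 12 only)
Why: C2 is the only α-CH2 of the C3 ketone (C4 is quaternary and the C9 enone has no α′ hydrogen), and in this Davis enolate hydroxylation the oxaziridine should deliver oxygen to the enolate face away from the axial C10 and C4 methyls, giving the equatorial C2 hydroxyl trans to the C10 methyl.

**Step 8**
Reactants: 13 α-hydroxy ketone
Product: 14 (4aR,6S,7S,8aR)-6,7-dihydroxy-2,5,5,8a-tetramethyl-4a,5,6,7,8,8a-hexahydronaphthalen-1(4H)-one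
Conditions: NaBH4, MeOH/CH2Cl2, −20 °C
Reagents that add atoms: none
Why: Borohydride should reduce the activated saturated α-hydroxy ketone well before the conjugated, doubly flanked C9 enone (as in the selective reduction of the saturated carbonyl of Wieland–Miescher ketone), and axial hydride delivery on the face away from the axial C4 and C10 methyls gives the equatorial C3 hydroxyl, cis to the C10 methyl and trans to the C2 hydroxyl.

**Step 9**
Reactants: 14 diol
Product: 15 (4aR,6S,7S,8aR)-6,7-(isopropylidenedioxy)-2,5,5,8a-tetramethyl-4a,5,6,7,8,8a-hexahydronaphthalen-1(4H)-one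
Conditions: Me2C(OMe)2, PPTS (cat.), CH2Cl2, rt
Reagents that add atoms: 2,2-dimethoxypropane, COC(C)(C)OC
Why: Acid-catalysed transacetalisation converts the trans-diequatorial vicinal diol into its trans-fused acetonide, which masks both hydroxyls for the base, borane and Mitsunobu steps that follow.

**Step 10**
Reactants: 15 acetonide enone
Product: 16 (4aS,6S,7S,8aR)-6,7-(isopropylidenedioxy)-2,5,5,8a-tetramethyl-1-methylidene-1,4,4a,5,6,7,8,8a-octahydronaphthalene
Conditions: Ph3PCH3Br, KOtBu, toluene, 90 °C
Reagents that add atoms: methyltriphenylphosphonium bromide, C[P+](c1ccccc1)(c1ccccc1)c1ccccc1.[Br-]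
Why: Wittig methylenation under the forcing potassium tert-butoxide/toluene conditions used for hindered ketones converts the C9 carbonyl, which has no α′ hydrogen, into the exocyclic C9=C11 alkene of a 7,9(11)-diene.

**Step 11**
Reactants: 16 diene
Product: 18 [(1R,4aS,6S,7S,8aR)-6,7-(isopropylidenedioxy)-2,5,5,8a-tetramethyl-1,4,4a,5,6,7,8,8a-octahydronaphthalen-1-yl]methanol, via B-alkyl-9-BBN adduct 17 (not isolated)
Conditions: 9-BBN, THF, 0 °C → rt; then NaOH, H2O2, 0 °C → rt
Reagents that add atoms: 9-borabicyclo[3.3.1]nonane, B1C2CCCC1CCC2 (boron and bicycle, in 17 only); hydrogen peroxide, OO (C11 oxygen)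
Why: 9-BBN hydroborates the terminal exocyclic carbon of the diene and leaves the trisubstituted C7=C8 alone; it approaches from the face opposite the axial C10 methyl, so hydrogen arrives at C9 trans to that methyl and, after oxidation with retention, the CH2OH group sits cis to it as in drimenol-type systems.

**Step 12**
Reactants: 18 C11 alcohol; 19 umbelliferone
Product: 20 7-{[(1R,4aS,6S,7S,8aR)-6,7-(isopropylidenedioxy)-2,5,5,8a-tetramethyl-1,4,4a,5,6,7,8,8a-octahydronaphthalen-1-yl]methoxy}-2H-chromen-2-one
Conditions: PPh3, DIAD, THF, 0 °C → rt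
Reagents that add atoms: none
Why: In this Mitsunobu etherification the acidic phenol of umbelliferone displaces the oxyphosphonium derived from the only free (primary) hydroxyl, and no stereocentre is involved.

**Step 13**
Reactants: 20 acetonide ether
Product: 21 7-{[(1R,4aS,6S,7S,8aR)-6,7-dihydroxy-2,5,5,8a-tetramethyl-1,4,4a,5,6,7,8,8a-octahydronaphthalen-1-yl]methoxy}-2H-chromen-2-one (target)
Conditions: AcOH/H2O (4:1), 40 °C
Reagents that add atoms: none
Why: Mild aqueous acid hydrolyses the strained trans-fused acetonide, while the aryl alkyl ether, the coumarin lactone and the trisubstituted alkene are stable under these conditions.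

**Compound list**

1 | (S)-carvone, (5S)-2-methyl-5-(prop-1-en-2-yl)cyclohex-2-en-1-one | CC1=CC[C@@H](CC1=O)C(C)=C | starting material
2 | lithium cross-conjugated dienolate of 1 (O–Li on C1, C1=C6) | [Li+].CC1=CC[C@@H](C=C1[O-])C(C)=C | intermediate
3 | (5S)-2,6-dimethyl-5-(prop-1-en-2-yl)cyclohex-2-en-1-one (6-methylcarvone, both C6 epimers) | CC1=CC[C@H](C(C)=C)C(C)C1=O | intermediate
4 | allyl bromide (3-bromoprop-1-ene) | C=CCBr | starting material
5 | lithium enolate of 3 (tetrasubstituted C1=C6) | [Li+].CC1=CC[C@H](C(C)=C)C(C)=C1[O-] | intermediate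
6 | (5R,6R)-2,6-dimethyl-6-(prop-2-en-1-yl)-5-(prop-1-en-2-yl)cyclohex-2-en-1-one (allyl trans to isopropenyl) | CC1=CC[C@H](C(C)=C)[C@@](C)(CC=C)C1=O | intermediate
7 | (5R,6R)-6-[3-(1,3,2-benzodioxaborol-2-yl)propyl]-2,6-dimethyl-5-(prop-1-en-2-yl)cyclohex-2-en-1-one | CC1=CC[C@H](C(C)=C)[C@@](C)(CCCB2Oc3ccccc3O2)C1=O | intermediate
8 | (5R,6R)-6-(3-hydroxypropyl)-2,6-dimethyl-5-(prop-1-en-2-yl)cyclohex-2-en-1-one | CC1=CC[C@H](C(C)=C)[C@@](C)(CCCO)C1=O | intermediate
9 | 3-[(1R,6R)-1,3-dimethyl-2-oxo-6-(prop-1-en-2-yl)cyclohex-3-en-1-yl]propanal | CC1=CC[C@H](C(C)=C)[C@@](C)(CCC=O)C1=O | intermediate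
10 | (4aR,6R,8aR)-6-hydroxy-2,5,5,8a-tetramethyl-4a,5,6,7,8,8a-hexahydronaphthalen-1(4H)-one (trans-fused; 3-OH cis to the C10 methyl) | CC1=CC[C@@H]2C(C)(C)[C@H](O)CC[C@@]2(C)C1=O | intermediate
11 | (4aR,8aR)-2,5,5,8a-tetramethyl-4,4a,5,7,8,8a-hexahydronaphthalene-1,6-dione | CC1=CC[C@@H]2C(C)(C)C(=O)CC[C@@]2(C)C1=O | intermediate
12 | potassium enolate of 11 (C2=C3–O–K in drimane numbering) | [K+].CC1=CC[C@@H]2C(C)(C)C([O-])=CC[C@@]2(C)C1=O | intermediate
13 | (4aR,7S,8aR)-7-hydroxy-2,5,5,8a-tetramethyl-4,4a,5,7,8,8a-hexahydronaphthalene-1,6-dione (2-OH trans to the C10 methyl) | CC1=CC[C@@H]2C(C)(C)C(=O)[C@@H](O)C[C@@]2(C)C1=O | intermediate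
14 | (4aR,6S,7S,8aR)-6,7-dihydroxy-2,5,5,8a-tetramethyl-4a,5,6,7,8,8a-hexahydronaphthalen-1(4H)-one (trans-diequatorial diol) | CC1=CC[C@@H]2C(C)(C)[C@H](O)[C@@H](O)C[C@@]2(C)C1=O | intermediate
15 | (4aR,6S,7S,8aR)-6,7-(isopropylidenedioxy)-2,5,5,8a-tetramethyl-4a,5,6,7,8,8a-hexahydronaphthalen-1(4H)-one (acetonide of 14) | CC1=CC[C@@H]2C(C)(C)[C@@H]3OC(C)(C)O[C@H]3C[C@@]2(C)C1=O | intermediate
16 | (4aS,6S,7S,8aR)-6,7-(isopropylidenedioxy)-2,5,5,8a-tetramethyl-1-methylidene-1,4,4a,5,6,7,8,8a-octahydronaphthalene | CC1=CC[C@@H]2C(C)(C)[C@@H]3OC(C)(C)O[C@H]3C[C@@]2(C)C1=C | intermediate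
17 | 9-BBN adduct of 16: B-alkyl-9-borabicyclo[3.3.1]nonane with boron on C11 and the C9 hydrogen trans to the C10 methyl | CC1=CC[C@@H]2C(C)(C)[C@@H]3OC(C)(C)O[C@H]3C[C@@]2(C)[C@@H]1CB1C2CCCC1CCC2 | intermediate
18 | [(1R,4aS,6S,7S,8aR)-6,7-(isopropylidenedioxy)-2,5,5,8a-tetramethyl-1,4,4a,5,6,7,8,8a-octahydronaphthalen-1-yl]methanol | CC1=CC[C@@H]2C(C)(C)[C@@H]3OC(C)(C)O[C@H]3C[C@@]2(C)[C@@H]1CO | intermediate
19 | umbelliferone (7-hydroxy-2H-chromen-2-one) | Oc1ccc2ccc(=O)oc2c1 | starting material
20 | 7-{[(1R,4aS,6S,7S,8aR)-6,7-(isopropylidenedioxy)-2,5,5,8a-tetramethyl-1,4,4a,5,6,7,8,8a-octahydronaphthalen-1-yl]methoxy}-2H-chromen-2-one | CC1=CC[C@@H]2C(C)(C)[C@@H]3OC(C)(C)O[C@H]3C[C@@]2(C)[C@@H]1COc1ccc2ccc(=O)oc2c1 | intermediate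
21 | 7-{[(1R,4aS,6S,7S,8aR)-6,7-dihydroxy-2,5,5,8a-tetramethyl-1,4,4a,5,6,7,8,8a-octahydronaphthalen-1-yl]methoxy}-2H-chromen-2-one | CC1=CC[C@@H]2C(C)(C)[C@H](O)[C@@H](O)C[C@@]2(C)[C@@H]1COc1ccc2ccc(=O)oc2c1 | target

**Step count and risks**

Total step count: 13. Longest linear sequence: 13 steps, from (S)-carvone 1 to 21.

Steps most likely to fail:

Step 5. The tertiary C4 radical may be reduced before it cyclises, the ring closure may reverse through β-scission of the C3 alkoxy radical, or the aldehyde may be consumed by the silane; each of these costs ring A. The fallback changes the acceptor to a nitrile and sets out from 9. Treatment of 9 with I2 and aqueous NH3 in THF should give 3-[(1R,6R)-1,3-dimethyl-2-oxo-6-(prop-1-en-2-yl)cyclohex-3-en-1-yl]propanenitrile F1. Under Fe(acac)3/PhSiH3 in ethanol the same C4 radical would add to the nitrile carbon (a known hydrogen-atom-transfer cyclisation of alkenyl nitriles), and reduction of the iminyl radical would give the ketimine (4aR,8aR)-6-imino-2,5,5,8a-tetramethyl-4a,5,6,7,8,8a-hexahydronaphthalen-1(4H)-one F2. Aqueous HCl work-up hydrolyses this to dione 11, where the route resumes; step 6 is then not needed.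

Step 10. The ylide may act as a base at C6 (γ-deprotonation of the enone) instead of adding to the shielded C9 carbonyl, so that conversion stalls and recovered enone deconjugates. The fallback is a Peterson olefination from 15. Addition of Me3SiCH2Li with CeCl3 in THF at −78 °C, a more nucleophilic and less basic reagent, should give (4aR,6S,7S,8aR)-6,7-(isopropylidenedioxy)-2,5,5,8a-tetramethyl-1-[(trimethylsilyl)methyl]-1,4,4a,5,6,7,8,8a-octahydronaphthalen-1-ol F3, with either configuration at the carbinol carbon. KH in THF then effects syn-elimination to diene 16, where the route resumes.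

Step 12. Displacement at the β-branched C11 oxyphosphonium may be slow, so that the betaine is diverted into hydrazide alkylation or elimination. The fallback forms the aryl–oxygen bond instead and sets out from 18. Palladium-catalysed C–O coupling of 18 with 7-bromo-2H-chromen-2-one (in place of 19), using [Pd(C3H5)Cl]2, the biaryl phosphine RockPhos and Cs2CO3 in toluene at 90 °C, should give 20 directly through oxidative addition of zerovalent palladium to the aryl bromide, and the route resumes there.

**Further compounds**

F1 | step 5 | 3-[(1R,6R)-1,3-dimethyl-2-oxo-6-(prop-1-en-2-yl)cyclohex-3-en-1-yl]propanenitrile | CC1=CC[C@H](C(C)=C)[C@@](C)(CCC#N)C1=O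
F2 | step 5 | (4aR,8aR)-6-imino-2,5,5,8a-tetramethyl-4a,5,6,7,8,8a-hexahydronaphthalen-1(4H)-one | CC1=CC[C@@H]2C(C)(C)C(=N)CC[C@@]2(C)C1=O
F3 | step 10 | (4aR,6S,7S,8aR)-6,7-(isopropylidenedioxy)-2,5,5,8a-tetramethyl-1-[(trimethylsilyl)methyl]-1,4,4a,5,6,7,8,8a-octahydronaphthalen-1-ol (carbinol carbon either configuration) | CC1=CC[C@@H]2C(C)(C)[C@@H]3OC(C)(C)O[C@H]3C[C@@]2(C)C1(O)C[Si](C)(C)C
F0 | step 12 | none | none
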